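**Retrosynthetic overview**
- The target 16 comes from diester 15 by reduction of both esters; 15 comes from aldehyde 13 by olefination, and 13 from the protected trans ester 12.
- The dihydrofuran ring is cut at C3–C3a and C7a–O1. O1–C2–C3 with C9 as an ester carbon is the β-hydroxy ester 5, nucleophilic at oxygen and at the α-carbon. C3a and C7a are adjacent ring A carbons, supplied as bromide and triflate in 8.
- Rings A and B are bought as benzene rings; the dihydrofuran ring is the only ring made (step 6). C2 is set by asymmetric transfer hydrogenation (step 3) and C3 by equilibration (step 7).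
- 5 comes from acetosyringone (MOM ether, Claisen acylation, reduction); 8 comes from 5-bromovanillin (triflate, dioxolane).

Key step: step 6

Remark: benzofuran numbering is used (O1, C2, C3, C3a, C4–C7, C7a; C9 is the carbon on C3), ring B is the syringyl ring, and because the kinetic C3 outcome of the annulation cannot be foreseen, an equilibration (step 7) is written in.

**Route**

Step 1
Reactants: 1 acetosyringone
Product: 2 1-[3,5-dimethoxy-4-(methoxymethoxy)phenyl]ethanone
Conditions: NaH (1.05 equiv), MOMCl, THF, 0 °C to rt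
Reagents that add atoms: chloromethyl methyl ether, COCCl
Why: Williamson O-alkylation of the sodium phenoxide; one equivalent of NaH removes only the phenol proton, and the MOM acetal is stable to all later basic steps.

Step 2
Reactants: 2 1-[3,5-dimethoxy-4-(methoxymethoxy)phenyl]ethanone; 3 dimethyl carbonate
Product: 4 methyl 3-[3,5-dimethoxy-4-(methoxymethoxy)phenyl]-3-oxopropanoate
Conditions: NaH (2.5 equiv), dimethyl carbonate (5 equiv), THF, reflux; then AcOH
Reagents that add atoms: dimethyl carbonate (3), COC(=O)OC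
Why: Crossed Claisen condensation of the methyl ketone enolate with the non-enolisable carbonate, driven by deprotonation of the β-keto ester formed.

Step 3
Reactants: 4 methyl 3-[3,5-dimethoxy-4-(methoxymethoxy)phenyl]-3-oxopropanoate
Product: 5 methyl (3R)-3-[3,5-dimethoxy-4-(methoxymethoxy)phenyl]-3-hydroxypropanoate
Conditions: RuCl[(R,R)-TsDPEN](p-cymene) (1 mol%), HCO2H–Et3N (5:2), EtOAc, 40 °C
Reagents that add atoms: none
Why: Noyori–Ikariya asymmetric transfer hydrogenation of an aryl ketone, in which a CH–π contact between the aryl ring and the cymene ligand fixes the face, so the (R,R)-ligand should give the 3R alcohol (the same sense by which the (S,S)-catalyst gives (S)-1-phenylethanol), and the buffered medium spares the MOM acetal.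

Step 4
Reactants: 6 5-bromovanillin
Product: 7 2-bromo-4-formyl-6-methoxyphenyl trifluoromethanesulfonate
Conditions: Tf2O, pyridine, CH2Cl2, 0 °C
Reagents that add atoms: trifluoromethanesulfonic anhydride, O=S(=O)(OS(=O)(=O)C(F)(F)F)C(F)(F)F
Why: O-sulfonylation of the acidic phenol; aldehyde and aryl bromide are inert.

Step 5
Reactants: 7 2-bromo-4-formyl-6-methoxyphenyl trifluoromethanesulfonate
Product: 8 2-bromo-4-(1,3-dioxolan-2-yl)-6-methoxyphenyl trifluoromethanesulfonate
Conditions: ethylene glycol, p-TsOH (cat.), toluene, reflux, Dean–Stark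
Reagents that add atoms: ethylene glycol, OCCO
Why: Acid-catalysed acetalisation with azeotropic removal of water; the electron-poor aldehyde acetalises readily and aryl triflates and bromides are stable to TsOH.

Step 6
Reactants: 5 methyl (3R)-3-[3,5-dimethoxy-4-(methoxymethoxy)phenyl]-3-hydroxypropanoate; 8 2-bromo-4-(1,3-dioxolan-2-yl)-6-methoxyphenyl trifluoromethanesulfonate
Product: 11 methyl (2R)-5-(1,3-dioxolan-2-yl)-2-[3,5-dimethoxy-4-(methoxymethoxy)phenyl]-7-methoxy-2,3-dihydro-1-benzofuran-3-carboxylate as its C3 epimers, via zinc alkoxide–enolate chelate 9 (not isolated), via C-arylated zinc alkoxide 10 (not isolated)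
Conditions: LDA (2.1 equiv), THF, −78 to −20 °C; ZnCl2 (1.1 equiv), −20 °C to rt; 8 (1.05 equiv), Pd(dba)2 (5 mol%), P(t-Bu)3 (5 mol%), rt; then t-BuXPhos (10 mol%), 65 °C; aq. NH4Cl
Reagents that add atoms: none
Why: Proposed new method: two equivalents of LDA give the alkoxide–enolate dianion of 5, which ZnCl2 converts into the six-membered zinc chelate 9; zerovalent palladium bearing P(t-Bu)3 inserts into the C–Br bond of 8, the enolate carbon passes from zinc to palladium and reductive elimination forms C3–C3a, giving 10. The added biaryl phosphine then allows insertion into the neighbouring C7a–OTf bond, the zinc-bound oxide is handed to the cationic arylpalladium centre, and C–O reductive elimination from the resulting six-membered oxapalladacycle (Pd, C7a, C3a, C3, C2, O) closes the five-membered dihydrofuran ring at C7a–O1. The closest known reactions are the palladium-catalysed α-arylation of zinc ester enolates with aryl bromides, the intramolecular palladium-catalysed etherification of aryl halides by secondary alcohols and the Fráter–Seebach α-alkylation of β-hydroxy ester dianions; their combination on one dianion and one bromo triflate has no precedent. C2 is the carbinol carbon of 5 and none of its bonds is broken, so its 3R configuration is carried over as 2R with retention, provided C–O reductive elimination outruns β-hydride loss from the palladium alkoxide, which the bulky di-tert-butyl biaryl phosphine is chosen to ensure. C3 is formed without dependable control (arylation of the chelate anti to the ring B aryl group would lead to the cis ring) and is settled in step 7. The step needs bromide to react before triflate and carbon before oxygen: P(t-Bu)3 on palladium discriminates strongly for bromide, the triflate is shielded between OMe and Br, zinc enolates transmetalate at room temperature where zinc alkoxides do not, and the covalent zinc–oxygen bond holds back retro-aldol cleavage of 10 and attack of the oxide at sulfur.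

Step 7
Reactants: 11 methyl (2R)-5-(1,3-dioxolan-2-yl)-2-[3,5-dimethoxy-4-(methoxymethoxy)phenyl]-7-methoxy-2,3-dihydro-1-benzofuran-3-carboxylate (C3 epimers)
Product: 12 methyl (2R,3R)-trans-5-(1,3-dioxolan-2-yl)-2-[3,5-dimethoxy-4-(methoxymethoxy)phenyl]-7-methoxy-2,3-dihydro-1-benzofuran-3-carboxylate
Conditions: NaOMe (0.2 equiv), MeOH–THF, 0 °C to rt
Reagents that add atoms: none
Why: Thermodynamic epimerisation through the C3 ester enolate, which should converge on the stable 2,3-trans isomer of a 2-aryl-2,3-dihydrobenzofuran-3-carboxylate, while C2 has no acidic hydrogen and keeps its R configuration.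

Step 8
Reactants: 12 methyl (2R,3R)-trans-5-(1,3-dioxolan-2-yl)-2-[3,5-dimethoxy-4-(methoxymethoxy)phenyl]-7-methoxy-2,3-dihydro-1-benzofuran-3-carboxylate
Product: 13 methyl (2R,3R)-5-formyl-2-(4-hydroxy-3,5-dimethoxyphenyl)-7-methoxy-2,3-dihydro-1-benzofuran-3-carboxylate
Conditions: 2 M aq. HCl–THF (1:2), 45 °C
Reagents that add atoms: water, O
Why: Acid-catalysed acetal hydrolysis removes the dioxolane and the MOM ether in one operation; the methyl ester and the ring should survive dilute acid, and C3 does not epimerise under acid.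

Step 9
Reactants: 13 methyl (2R,3R)-5-formyl-2-(4-hydroxy-3,5-dimethoxyphenyl)-7-methoxy-2,3-dihydro-1-benzofuran-3-carboxylate; 14 triethyl phosphonoacetate
Product: 15 methyl (2R,3R)-5-[(E)-3-ethoxy-3-oxoprop-1-enyl]-2-(4-hydroxy-3,5-dimethoxyphenyl)-7-methoxy-2,3-dihydro-1-benzofuran-3-carboxylate
Conditions: LiCl, DBU (2.5 equiv), MeCN, 0 °C to rt
Reagents that add atoms: triethyl phosphonoacetate (14), CCOC(=O)CP(=O)(OCC)OCC
Why: Horner–Wadsworth–Emmons olefination under Masamune–Roush conditions, E-selective for aromatic aldehydes and mild enough for the free phenol and the C3 ester, which already sits trans.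

Step 10
Reactants: 15 methyl (2R,3R)-5-[(E)-3-ethoxy-3-oxoprop-1-enyl]-2-(4-hydroxy-3,5-dimethoxyphenyl)-7-methoxy-2,3-dihydro-1-benzofuran-3-carboxylate
Product: 16 4-[(2R,3S)-3-(hydroxymethyl)-5-[(E)-3-hydroxyprop-1-enyl]-7-methoxy-2,3-dihydro-1-benzofuran-2-yl]-2,6-dimethoxyphenol (target)
Conditions: i-Bu2AlH (7 equiv), THF, −78 to 0 °C; aq. potassium sodium tartrate
Reagents that add atoms: none
Why: Aluminium hydride 1,2-reduction of both esters to the allylic and the C9 primary alcohol without conjugate reduction; no stereocentre is touched, and the C3 descriptor changes from R to S only through the CIP priorities.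

**Compound list**
1 | 1-(4-hydroxy-3,5-dimethoxyphenyl)ethanone (acetosyringone) | CC(=O)c1cc(OC)c(O)c(OC)c1 | starting material
2 | 1-[3,5-dimethoxy-4-(methoxymethoxy)phenyl]ethanone | CC(=O)c1cc(OC)c(OCOC)c(OC)c1 | intermediate
3 | dimethyl carbonate | COC(=O)OC | starting material
4 | methyl 3-[3,5-dimethoxy-4-(methoxymethoxy)phenyl]-3-oxopropanoate | COC(=O)CC(=O)c1cc(OC)c(OCOC)c(OC)c1 | intermediate
5 | methyl (3R)-3-[3,5-dimethoxy-4-(methoxymethoxy)phenyl]-3-hydroxypropanoate | COc1cc([C@H](O)CC(=O)OC)cc(OC)c1OCOC | intermediate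
6 | 5-bromovanillin (3-bromo-4-hydroxy-5-methoxybenzaldehyde) | COc1cc(C=O)cc(Br)c1O | starting material
7 | 2-bromo-4-formyl-6-methoxyphenyl trifluoromethanesulfonate | COc1cc(C=O)cc(Br)c1OS(=O)(=O)C(F)(F)F | intermediate
8 | 2-bromo-4-(1,3-dioxolan-2-yl)-6-methoxyphenyl trifluoromethanesulfonate | COc1cc(C2OCCO2)cc(Br)c1OS(=O)(=O)C(F)(F)F | intermediate
9 | zinc alkoxide–enolate chelate of 5 (zinc bound to the C3 oxide and the enolate oxygen; 3R) | COC1=C[C@H](c2cc(OC)c(OCOC)c(OC)c2)O[Zn]O1 | intermediate
10 | methyl (3R)-3-(bromozincoxy)-3-[3,5-dimethoxy-4-(methoxymethoxy)phenyl]-2-[5-(1,3-dioxolan-2-yl)-3-methoxy-2-(trifluoromethanesulfonyloxy)phenyl]propanoate (C2 not defined) | COC(=O)C(c1cc(C2OCCO2)cc(OC)c1OS(=O)(=O)C(F)(F)F)[C@@H](O[Zn]Br)c1cc(OC)c(OCOC)c(OC)c1 | intermediate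
11 | methyl (2R)-5-(1,3-dioxolan-2-yl)-2-[3,5-dimethoxy-4-(methoxymethoxy)phenyl]-7-methoxy-2,3-dihydro-1-benzofuran-3-carboxylate (C3 epimers) | COc1cc([C@@H]2Oc3c(OC)cc(C4OCCO4)cc3C2C(=O)OC)cc(OC)c1OCOC | intermediate
12 | methyl (2R,3R)-trans-5-(1,3-dioxolan-2-yl)-2-[3,5-dimethoxy-4-(methoxymethoxy)phenyl]-7-methoxy-2,3-dihydro-1-benzofuran-3-carboxylate | COc1cc([C@@H]2Oc3c(OC)cc(C4OCCO4)cc3[C@H]2C(=O)OC)cc(OC)c1OCOC | intermediate
13 | methyl (2R,3R)-5-formyl-2-(4-hydroxy-3,5-dimethoxyphenyl)-7-methoxy-2,3-dihydro-1-benzofuran-3-carboxylate | COc1cc([C@@H]2Oc3c(OC)cc(C=O)cc3[C@H]2C(=O)OC)cc(OC)c1O | intermediate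
14 | triethyl phosphonoacetate | CCOC(=O)CP(=O)(OCC)OCC | starting material
15 | methyl (2R,3R)-5-[(E)-3-ethoxy-3-oxoprop-1-enyl]-2-(4-hydroxy-3,5-dimethoxyphenyl)-7-methoxy-2,3-dihydro-1-benzofuran-3-carboxylate | COc1cc([C@@H]2Oc3c(OC)cc(/C=C/C(=O)OCC)cc3[C@H]2C(=O)OC)cc(OC)c1O | intermediate
16 | 4-[(2R,3S)-3-(hydroxymethyl)-5-[(E)-3-hydroxyprop-1-enyl]-7-methoxy-2,3-dihydro-1-benzofuran-2-yl]-2,6-dimethoxyphenol | COc1cc([C@@H]2Oc3c(OC)cc(/C=C/CO)cc3[C@H]2CO)cc(OC)c1O | target

**Step count**
Total: 10 steps. Longest linear sequence: 8 steps (1, 2, 3, 6, 7, 8, 9, 10).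

**Steps most likely to fail**

Step 6 (proposed new method).
- Stalling: after the C–C coupling the hindered triflate may resist insertion, or the zinc-bound oxide may not pass to palladium, so that the reaction stops at the open-chain stage.
- β-Hydride loss: the palladium alkoxide may give the ketone and the reduced arene.
- Erosion of C2: retro-aldol cleavage of the arylated aldolate, or triflyl transfer to the oxide followed by displacement.

Fallback, by known chemistry (dirhodium-carbenoid C–H insertion, established for cis-2-aryl-2,3-dihydrobenzofuran-3-carboxylates): it sets out from 6 and returns at 12. Commercial 4-hydroxy-3,5-dimethoxybenzyl alcohol is MOM-protected at the phenol (MOMCl, K2CO3, acetone) to [3,5-dimethoxy-4-(methoxymethoxy)phenyl]methanol F1. Mitsunobu etherification of 6 with F1 (PPh3, DIAD, THF) gives 3-bromo-4-{[3,5-dimethoxy-4-(methoxymethoxy)phenyl]methoxy}-5-methoxybenzaldehyde F2. Aprotic acetalisation (TMSOCH2CH2OTMS, cat. TMSOTf, CH2Cl2, −78 °C) gives 2-(3-bromo-4-{[3,5-dimethoxy-4-(methoxymethoxy)phenyl]methoxy}-5-methoxyphenyl)-1,3-dioxolane F3. Palladium-catalysed coupling of the aryl bromide with the Reformatsky reagent BrZnCH2CO2Me (Pd(dba)2, P(t-Bu)3, THF, rt) gives methyl 2-[2-{[3,5-dimethoxy-4-(methoxymethoxy)phenyl]methoxy}-5-(1,3-dioxolan-2-yl)-3-methoxyphenyl]acetate F4. Diazo transfer (p-ABSA, DBU, MeCN) gives methyl 2-diazo-2-[2-{[3,5-dimethoxy-4-(methoxymethoxy)phenyl]methoxy}-5-(1,3-dioxolan-2-yl)-3-methoxyphenyl]acetate F5. The chiral dirhodium tetracarboxylate Rh2(S-PTTL)4 (toluene, −60 °C) should insert the carbenoid into a benzylic O–CH2 hydrogen bond and close the five-membered ring to methyl (2R,3S)-cis-5-(1,3-dioxolan-2-yl)-2-[3,5-dimethoxy-4-(methoxymethoxy)phenyl]-7-methoxy-2,3-dihydro-1-benzofuran-3-carboxylate F6; the mirror-image catalyst is taken should the sense prove opposite. F6 is epimerised at C3 as in step 7 to give 12.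

Step 8.
- Ring opening: once the MOM group is lost, the 4-hydroxyaryl group can assist acid ionisation of the benzylic C2–O bond, with ring opening or C2 epimerisation.
- Ester hydrolysis: the methyl ester may be partly cleaved.

Fallback: the two acetals are removed in separate operations on either side of the olefination, and the MOM group is cleaved without protic acid; it sets out from 12 and returns at 15. PPTS in wet acetone (50 °C) removes only the dioxolane to give methyl (2R,3R)-2-[3,5-dimethoxy-4-(methoxymethoxy)phenyl]-5-formyl-7-methoxy-2,3-dihydro-1-benzofuran-3-carboxylate F7. Olefination with 14 as in step 9 gives methyl (2R,3R)-2-[3,5-dimethoxy-4-(methoxymethoxy)phenyl]-5-[(E)-3-ethoxy-3-oxoprop-1-enyl]-7-methoxy-2,3-dihydro-1-benzofuran-3-carboxylate F8. ZnBr2 and n-PrSH (CH2Cl2, 0 °C) cleave the MOM ether by thiol capture of the oxocarbenium ion and give 15.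

Step 3.
- Slow hydride transfer to the electron-rich, enolisable keto ester.
- Incomplete facial selectivity, which would carry through as lowered enantiopurity at C2.

Fallback: reduction without stereocontrol followed by enzymatic kinetic resolution; it sets out from 4 and returns at 5. NaBH4 (MeOH, 0 °C) gives racemic methyl 3-[3,5-dimethoxy-4-(methoxymethoxy)phenyl]-3-hydroxypropanoate F9. Burkholderia cepacia lipase with vinyl acetate in MTBE is expected, by the empirical size rule for secondary alcohols, to acylate the 3R enantiomer. This gives methyl (3R)-3-acetoxy-3-[3,5-dimethoxy-4-(methoxymethoxy)phenyl]propanoate F10 beside unreacted methyl (3S)-3-[3,5-dimethoxy-4-(methoxymethoxy)phenyl]-3-hydroxypropanoate F11, separated by chromatography. Methanolysis of F10 with the same lipase (MeOH, MTBE) gives 5. F11 can be returned to 4 by Dess–Martin oxidation.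

**Further compounds**
F1 | step 6 | [3,5-dimethoxy-4-(methoxymethoxy)phenyl]methanol | COCOc1c(OC)cc(CO)cc1OC
F2 | step 6 | 3-bromo-4-{[3,5-dimethoxy-4-(methoxymethoxy)phenyl]methoxy}-5-methoxybenzaldehyde | COc1cc(C=O)cc(Br)c1OCc1cc(OC)c(OCOC)c(OC)c1
F3 | step 6 | 2-(3-bromo-4-{[3,5-dimethoxy-4-(methoxymethoxy)phenyl]methoxy}-5-methoxyphenyl)-1,3-dioxolane | COc1cc(C2OCCO2)cc(Br)c1OCc1cc(OC)c(OCOC)c(OC)c1
F4 | step 6 | methyl 2-[2-{[3,5-dimethoxy-4-(methoxymethoxy)phenyl]methoxy}-5-(1,3-dioxolan-2-yl)-3-methoxyphenyl]acetate | COC(=O)Cc1cc(C2OCCO2)cc(OC)c1OCc1cc(OC)c(OCOC)c(OC)c1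
F5 | step 6 | methyl 2-diazo-2-[2-{[3,5-dimethoxy-4-(methoxymethoxy)phenyl]methoxy}-5-(1,3-dioxolan-2-yl)-3-methoxyphenyl]acetate | COC(=O)C(=[N+]=[N-])c1cc(C2OCCO2)cc(OC)c1OCc1cc(OC)c(OCOC)c(OC)c1
F6 | step 6 | methyl (2R,3S)-cis-5-(1,3-dioxolan-2-yl)-2-[3,5-dimethoxy-4-(methoxymethoxy)phenyl]-7-methoxy-2,3-dihydro-1-benzofuran-3-carboxylate | COc1cc([C@@H]2Oc3c(OC)cc(C4OCCO4)cc3[C@@H]2C(=O)OC)cc(OC)c1OCOC
F7 | step 8 | methyl (2R,3R)-2-[3,5-dimethoxy-4-(methoxymethoxy)phenyl]-5-formyl-7-methoxy-2,3-dihydro-1-benzofuran-3-carboxylate | COc1cc([C@@H]2Oc3c(OC)cc(C=O)cc3[C@H]2C(=O)OC)cc(OC)c1OCOC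
F8 | step 8 | methyl (2R,3R)-2-[3,5-dimethoxy-4-(methoxymethoxy)phenyl]-5-[(E)-3-ethoxy-3-oxoprop-1-enyl]-7-methoxy-2,3-dihydro-1-benzofuran-3-carboxylate | COc1cc([C@@H]2Oc3c(OC)cc(/C=C/C(=O)OCC)cc3[C@H]2C(=O)OC)cc(OC)c1OCOC
F9 | step 3 | racemic methyl 3-[3,5-dimethoxy-4-(methoxymethoxy)phenyl]-3-hydroxypropanoate | COc1cc(C(O)CC(=O)OC)cc(OC)c1OCOC
F10 | step 3 | methyl (3R)-3-acetoxy-3-[3,5-dimethoxy-4-(methoxymethoxy)phenyl]propanoate | COc1cc([C@H](OC(C)=O)CC(=O)OC)cc(OC)c1OCOC
F11 | step 3 | methyl (3S)-3-[3,5-dimethoxy-4-(methoxymethoxy)phenyl]-3-hydroxypropanoate | COc1cc([C@@H](O)CC(=O)OC)cc(OC)c1OCOC
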